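**Retrosynthetic overview**
1. Target 10 ⇒ hexa-O-benzyl ether 9 by global hydrogenolysis under neutral conditions.
2. 9 ⇒ biaryl bis(2'-hydroxychalcone) 8: both rings C are closed last and together by a double enantioselective oxa-Michael addition, which forms the O1–C2 and O1''–C2'' bonds and sets both stereocentres.
3. 8 ⇒ diacetyl biaryl 5 + 2 × aldehyde 6 (rings B bought intact). The only free phenol of 8 is para to the biaryl bond, so only the 6,6''-linked flavanone can form.
4. 5 ⇒ biaryl 4 (ring acetylation) ⇒ 2 × silyl ether 2 (lithiation between the two OBn groups, oxidative homocoupling) ⇒ phenol 1.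
5. Ring order: the two rings A are joined first (biaryl), then both rings C are formed in one step.

Assumption: the target SMILES fixes C2 and C2'' as S and leaves the hindered 6,6'' biaryl axis undefined, so the axis is not controlled (5, 7, 8, 9 and 10 are carried as formed with respect to it); 1 and 6 are bought (1 is otherwise one step from phloroglucinol and BnBr).

Catalyst K (prepared beforehand, not counted as a step): 1-[3,5-bis(trifluoromethyl)phenyl]-3-[3,3-dimethyl-1-{[tris(4-methoxyphenyl)-λ5-phosphanylidene]amino}butan-2-yl]thiourea, COc1ccc(cc1)P(=NCC(NC(=S)Nc1cc(cc(c1)C(F)(F)F)C(F)(F)F)C(C)(C)C)(c1ccc(OC)cc1)c1ccc(OC)cc1. It is a bifunctional iminophosphorane/thiourea made from one enantiomer of tert-leucine (the SMILES omits its configuration). The sense of induction is checked on the monomeric model chalcone; that run settles which enantiomer of the catalyst is used.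

**Route**

Step 1
Reactants: 1 3,5-bis(benzyloxy)phenol
Product: 2 [3,5-bis(benzyloxy)phenoxy]triisopropylsilane
Conditions: TIPSCl, imidazole, DMF, rt
Reagents that add atoms: triisopropylsilyl chloride, CC(C)[Si](Cl)(C(C)C)C(C)C
Why: Silyl ether formation at the only free OH; the bulky, non-coordinating OSi(iPr)3 group blocks lithiation next to it and marks the oxygen that will later become O1 of ring C.

Step 2
Reactants: 2 [3,5-bis(benzyloxy)phenoxy]triisopropylsilane (two molecules couple)
Product: 4 2,2',6,6'-tetrakis(benzyloxy)-4,4'-bis(triisopropylsilyloxy)-1,1'-biphenyl, via aryllithium 3 (not isolated)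
Conditions: n-BuLi (1.1 equiv), THF, 0 °C → rt, 2 h; then anhydrous FeCl3 (1.1 equiv), −78 °C → rt
Reagents that add atoms: n-butyllithium, [Li]CCCC (its lithium stands in intermediate 3 only; product 4 holds no reagent atoms)
Why: Directed ortho-metalation takes place at the carbon flanked by the two coordinating OBn groups (para to the silyloxy group), and FeCl3-mediated oxidative homocoupling of the 2,6-dialkoxyaryllithium gives the tetra-ortho-oxygenated biaryl, as is established for 2,6-dimethoxyphenyllithium.

Step 3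
Reactants: 4 2,2',6,6'-tetrakis(benzyloxy)-4,4'-bis(triisopropylsilyloxy)-1,1'-biphenyl
Product: 5 1,1'-[2,2',6,6'-tetrakis(benzyloxy)-4,4'-bis(triisopropylsilyloxy)-1,1'-biphenyl-3,3'-diyl]di(ethan-1-one)
Conditions: AcOH (6 equiv), (CF3CO)2O (6 equiv), CH2Cl2, 0 °C → rt
Reagents that add atoms: acetic acid, CC(=O)O
Why: Friedel–Crafts acylation by the mixed anhydride acetyl trifluoroacetate at the only open, phloroglucinol-type activated position of each ring (positions 3 and 5 are equivalent and the first acetyl deactivates its ring), under conditions too mild to cleave benzyl or aryl silyl ethers; no stereocentre of the target is formed.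

Step 4
Reactants: 5 the 3,3'-diacetyl bis-silyl ether; 6 4-(benzyloxy)benzaldehyde (2.5 equiv)
Product: 8 (2E,2'E)-1,1'-[2,2',6,6'-tetrakis(benzyloxy)-4,4'-dihydroxy-1,1'-biphenyl-3,3'-diyl]bis{3-[4-(benzyloxy)phenyl]prop-2-en-1-one}, via desilylated diketone 7 (not isolated)
Conditions: KOH (50% aq, excess), EtOH/THF, rt → 40 °C, 48 h; then cold 1 M HCl to pH 5
Reagents that add atoms: none
Why: Hydroxide cleaves the aryl silyl ethers activated by the ortho acetyl groups, and the resulting 2-hydroxyacetophenone phenoxides undergo Claisen–Schmidt (crossed aldol) condensation with non-enolisable 6 to the E,E bis-chalcone, which stays open as its phenoxide in strong base and is set free by cold acidification.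

Step 5
Reactants: 8 the biaryl bis(2'-hydroxychalcone)
Product: 9 (2S,2''S)-5,5'',7,7''-tetrakis(benzyloxy)-2,2''-bis[4-(benzyloxy)phenyl]-2,2'',3,3''-tetrahydro-4H,4''H-6,6''-bichromene-4,4''-dione
Conditions: catalyst K (20 mol%, enantiomer giving the 2S,2''S product), toluene, 4 Å molecular sieves, −20 °C, 48–72 h; then AcOH quench, SiO2 filtration
Reagents that add atoms: none
Why: Proposed new method: double, catalyst-controlled enantioselective 6-endo oxa-Michael cyclisation of a non-activated biaryl bis(2'-hydroxychalcone); the superbasic iminophosphorane deprotonates the chelated 2'-OH (the only acidic site, since all other phenols are benzylated) to a chiral iminophosphonium phenoxide ion pair, the thiourea binds the enone carbonyl and the developing enolate so that the phenoxide adds to one face of the enone (setting C2 and C2'' as S), and the P=N–H+ protonates the enolate; the two enones react independently, so the (2R,2''R) enantiomer is statistically suppressed and the minor (2S,2''R) diastereomer is removed by chromatography; the aroyl group twisted out of plane by the flanking OBn favours ring closure and keeps retro-addition slow at −20 °C; closest known reaction type: bifunctional base/thiourea-catalysed intramolecular oxa-Michael addition of activated 2'-hydroxychalcones and iminophosphorane-catalysed oxa-Michael addition of alcohols to unsaturated esters.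

Step 6
Reactants: 9 the (2S,2''S)-hexa-O-benzyl biflavanone
Product: 10 succedaneaflavanone, (2S,2''S)-5,5'',7,7''-tetrahydroxy-2,2''-bis(4-hydroxyphenyl)-2,2'',3,3''-tetrahydro-4H,4''H-6,6''-bichromene-4,4''-dione
Conditions: H2 (1 atm), 10% Pd/C, EtOAc/MeOH 1:1, rt; stop at full debenzylation
Reagents that add atoms: none
Why: Heterogeneous hydrogenolysis of the six benzyl aryl ethers under neutral conditions, which offers no phenoxide/enolate ring-opening pathway and so leaves the C2 and C2'' configurations untouched.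

**Compound list**
1 | 3,5-bis(benzyloxy)phenol | Oc1cc(OCc2ccccc2)cc(OCc2ccccc2)c1 | starting material
2 | [3,5-bis(benzyloxy)phenoxy]triisopropylsilane | CC(C)[Si](Oc1cc(OCc2ccccc2)cc(OCc2ccccc2)c1)(C(C)C)C(C)C | intermediate
3 | [2,6-bis(benzyloxy)-4-(triisopropylsilyloxy)phenyl]lithium | [Li]c1c(OCc2ccccc2)cc(O[Si](C(C)C)(C(C)C)C(C)C)cc1OCc1ccccc1 | intermediate (not isolated)
4 | 2,2',6,6'-tetrakis(benzyloxy)-4,4'-bis(triisopropylsilyloxy)-1,1'-biphenyl | CC(C)[Si](Oc1cc(OCc2ccccc2)c(-c2c(OCc3ccccc3)cc(O[Si](C(C)C)(C(C)C)C(C)C)cc2OCc2ccccc2)c(OCc2ccccc2)c1)(C(C)C)C(C)C | intermediate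
5 | 1,1'-[2,2',6,6'-tetrakis(benzyloxy)-4,4'-bis(triisopropylsilyloxy)-1,1'-biphenyl-3,3'-diyl]di(ethan-1-one) | CC(=O)c1c(O[Si](C(C)C)(C(C)C)C(C)C)cc(OCc2ccccc2)c(-c2c(OCc3ccccc3)cc(O[Si](C(C)C)(C(C)C)C(C)C)c(C(C)=O)c2OCc2ccccc2)c1OCc1ccccc1 | intermediate
6 | 4-(benzyloxy)benzaldehyde | O=Cc1ccc(OCc2ccccc2)cc1 | starting material
7 | 1,1'-[2,2',6,6'-tetrakis(benzyloxy)-4,4'-dihydroxy-1,1'-biphenyl-3,3'-diyl]di(ethan-1-one) (present as its dipotassium phenoxide) | CC(=O)c1c(O)cc(OCc2ccccc2)c(-c2c(OCc3ccccc3)cc(O)c(C(C)=O)c2OCc2ccccc2)c1OCc1ccccc1 | intermediate (not isolated)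
8 | (2E,2'E)-1,1'-[2,2',6,6'-tetrakis(benzyloxy)-4,4'-dihydroxy-1,1'-biphenyl-3,3'-diyl]bis{3-[4-(benzyloxy)phenyl]prop-2-en-1-one} | O=C(/C=C/c1ccc(OCc2ccccc2)cc1)c1c(O)cc(OCc2ccccc2)c(-c2c(OCc3ccccc3)cc(O)c(C(=O)/C=C/c3ccc(OCc4ccccc4)cc3)c2OCc2ccccc2)c1OCc1ccccc1 | intermediate
9 | (2S,2''S)-5,5'',7,7''-tetrakis(benzyloxy)-2,2''-bis[4-(benzyloxy)phenyl]-2,2'',3,3''-tetrahydro-4H,4''H-6,6''-bichromene-4,4''-dione | O=C1C[C@@H](c2ccc(OCc3ccccc3)cc2)Oc2cc(OCc3ccccc3)c(-c3c(OCc4ccccc4)cc4c(c3OCc3ccccc3)C(=O)C[C@@H](c3ccc(OCc5ccccc5)cc3)O4)c(OCc3ccccc3)c21 | intermediate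
10 | succedaneaflavanone, (2S,2''S)-6,6''-binaringenin | O=C1C[C@@H](c2ccc(O)cc2)Oc2cc(O)c(-c3c(O)cc4c(c3O)C(=O)C[C@@H](c3ccc(O)cc3)O4)c(O)c21 | target

**Totals**
Total step count: 6. Longest linear sequence: 6 steps (1 → 10); aldehyde 6 is bought.

**Three steps most likely to fail**

Step 2 (oxidative homocoupling to a tetra-ortho-substituted biaryl). The fallback sets out from compound 2 and changes from oxidative coupling of the organolithium to reductive coupling of an aryl halide. Aryllithium 3 is generated as before and quenched with iodine to give the aryl iodide {[3,5-bis(benzyloxy)-4-iodophenyl]oxy}triisopropylsilane F1. Classical Ullmann homocoupling of F1 (activated copper powder, DMF, 150 °C) then gives the biaryl and comes back to the route at compound 4.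

Step 3 (acylation at the hindered position next to the silyloxy group in an acidic medium). The fallback sets out from compound 4 and builds the acetyl group through ortho-selective phenol chemistry instead of a Friedel–Crafts reaction. Bu4NF in THF removes both silyl groups to give 2,2',6,6'-tetrakis(benzyloxy)-1,1'-biphenyl-4,4'-diol F2. Magnesium-mediated ortho-formylation (MgCl2, Et3N, paraformaldehyde, MeCN, reflux) gives 2,2',6,6'-tetrakis(benzyloxy)-4,4'-dihydroxy-1,1'-biphenyl-3,3'-dicarbaldehyde F3. Excess MeMgBr in THF at 0 °C gives the bis-carbinol 2,2',6,6'-tetrakis(benzyloxy)-3,3'-bis(1-hydroxyethyl)-1,1'-biphenyl-4,4'-diol F4. Benzylic oxidation with MnO2 in CH2Cl2 comes back to the route at compound 7, which is then condensed with 6 under the KOH conditions of step 4.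

Step 5 (the proposed new double asymmetric cyclisation; at risk from low selectivity or erosion by retro-addition). The fallback sets out from compound 8 and uses known chemistry only. Classical isomerisation with NaOAc in refluxing EtOH gives the hexa-O-benzyl 6,6''-biflavanone as the statistical mixture of C2/C2'' stereoisomers F5. Preparative chiral SFC or HPLC on a polysaccharide carbamate phase isolates the (2S,2''S) isomer and comes back to the route at compound 9. The unwanted isomers can be re-equilibrated with NaOAc and recycled.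

**Further compounds**
F1 | step 2 | {[3,5-bis(benzyloxy)-4-iodophenyl]oxy}triisopropylsilane | CC(C)[Si](Oc1cc(OCc2ccccc2)c(I)c(OCc2ccccc2)c1)(C(C)C)C(C)C
F2 | step 3 | 2,2',6,6'-tetrakis(benzyloxy)-1,1'-biphenyl-4,4'-diol | Oc1cc(OCc2ccccc2)c(-c2c(OCc3ccccc3)cc(O)cc2OCc2ccccc2)c(OCc2ccccc2)c1
F3 | step 3 | 2,2',6,6'-tetrakis(benzyloxy)-4,4'-dihydroxy-1,1'-biphenyl-3,3'-dicarbaldehyde | O=Cc1c(O)cc(OCc2ccccc2)c(-c2c(OCc3ccccc3)cc(O)c(C=O)c2OCc2ccccc2)c1OCc1ccccc1
F4 | step 3 | 2,2',6,6'-tetrakis(benzyloxy)-3,3'-bis(1-hydroxyethyl)-1,1'-biphenyl-4,4'-diol (mixture of diastereomers) | CC(O)c1c(O)cc(OCc2ccccc2)c(-c2c(OCc3ccccc3)cc(O)c(C(C)O)c2OCc2ccccc2)c1OCc1ccccc1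
F5 | step 5 | hexa-O-benzyl 6,6''-binaringenin, mixture of C2/C2'' stereoisomers | O=C1CC(c2ccc(OCc3ccccc3)cc2)Oc2cc(OCc3ccccc3)c(-c3c(OCc4ccccc4)cc4c(c3OCc3ccccc3)C(=O)CC(c3ccc(OCc5ccccc5)cc3)O4)c(OCc3ccccc3)c21
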